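The C5–C10 bond of the cyclohexane ring is the disconnection on which everything rests. It joins the methine bearing the acrolein unit to the quaternary carbon bearing the methyl group and the oxirane. The precursor is open-chain at that bond: a trans-disubstituted α-methylene-γ-butyrolactone with an allylsilane arm on C7 and a trisubstituted epoxide arm on C8. Lewis-acid epoxide–allylsilane cyclization closes the six-membered ring, sets quaternary C10 by stereospecific inversion and C5 through a lactone-anchored chair, creates the exocyclic methylene of the acrolein unit and leaves a C1 hydroxyl through which the oxirane is later closed. The step exploits the 1,2-relation of quaternary C10 to the oxygenated C1 of the oxirane ring.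

Key step: step 14

Numbering used throughout: cyclohexane ring C5–C6–C7–C8–C9–C10; C5 carries C4(=C3H2)–C15HO, C6 the angelate, C7 and C8 the lactone C11(=C13H2)–C12(=O)–O, C9 the hydroxyl, C10 the methyl C14 and the oxirane C1–C2.

Remark: the bisphosphine antipode in step 6 and the D-fructose-derived ketone in step 9 are taken to be those that deliver the configurations drawn; the ketone assignment follows the spiro transition-state model for (E)-alkenes.

Step 1
Reactants: 1 prop-2-yn-1-ol; 2 (trimethylsilyl)methylmagnesium chloride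
Product: 4 (2E)-3-iodo-2-[(trimethylsilyl)methyl]prop-2-en-1-ol, via alkenylmagnesium alkoxide 3 (not isolated)
Conditions: 2 (2.5 equiv), CuI (10 mol%), THF, 0 °C to rt; then I2, −78 to 0 °C
Reagents that add atoms: iodine, II
Why: Copper-catalysed anti-carbomagnesiation of the propargylic alkoxide should place the silylmethyl group on the inner alkyne carbon and magnesium cis to the CH2O group in a five-membered chelate, and iodinolysis with retention then gives the vinyl iodide of defined geometry.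

Step 2
Reactants: 4 (2E)-3-iodo-2-[(trimethylsilyl)methyl]prop-2-en-1-ol
Product: 5 tert-butyl({(2E)-3-iodo-2-[(trimethylsilyl)methyl]prop-2-en-1-yl}oxy)diphenylsilane
Conditions: TBDPSCl, imidazole, CH2Cl2, rt
Reagents that add atoms: tert-butyl(chloro)diphenylsilane, CC(C)(C)[Si](Cl)(c1ccccc1)c1ccccc1
Why: Routine silylation of the primary alcohol, the bulky silyl group being chosen to resist 1,4-migration from oxygen to carbon in step 3.

Step 3
Reactants: 5 tert-butyl({(2E)-3-iodo-2-[(trimethylsilyl)methyl]prop-2-en-1-yl}oxy)diphenylsilane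
Product: 7 (2E)-4-{[tert-butyl(diphenyl)silyl]oxy}-3-[(trimethylsilyl)methyl]but-2-enal, via alkenyllithium 6 (not isolated)
Conditions: t-BuLi (2.1 equiv), Et2O, −78 °C; then DMF, −78 °C; aq. NH4Cl
Reagents that add atoms: N,N-dimethylformamide, CN(C)C=O
Why: Iodine–lithium exchange proceeds with retention of alkene geometry, and formylation of the alkenyllithium with DMF (Bouveault aldehyde synthesis) should give the enal with the formyl group cis to CH2OSi.

Step 4
Reactants: 8 3-methylbut-2-en-1-ol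
Product: 9 tert-butyldimethyl[(3-methylbut-2-en-1-yl)oxy]silane
Conditions: TBSCl, imidazole, CH2Cl2, rt
Reagents that add atoms: tert-butyl(chloro)dimethylsilane, CC(C)(C)[Si](C)(C)Cl
Why: Routine silylation of a primary allylic alcohol.

Step 5
Reactants: 9 tert-butyldimethyl[(3-methylbut-2-en-1-yl)oxy]silane
Product: 10 (2E)-4-{[tert-butyl(dimethyl)silyl]oxy}-2-methylbut-2-en-1-ol
Conditions: SeO2 (0.3 equiv), t-BuOOH, salicylic acid (cat.), CH2Cl2, rt
Reagents that add atoms: tert-butyl hydroperoxide, CC(C)(C)OO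
Why: Selenium dioxide allylic oxidation (ene reaction followed by [2,3]-sigmatropic shift) should hydroxylate selectively the (E)-methyl group of the gem-dimethyl alkene.

Step 6
Reactants: 10 (2E)-4-{[tert-butyl(dimethyl)silyl]oxy}-2-methylbut-2-en-1-ol; 11 prop-2-ene-1,1-diyl diacetate
Product: 13 (3R,4S,5E)-7-{[tert-butyl(dimethyl)silyl]oxy}-5-methylhepta-1,5-diene-3,4-diol, via monoacetate 12 (not isolated)
Conditions: [Ir(cod)Cl]2 (2.5 mol%), SEGPHOS (5 mol%, antipode leading to 13), 4-cyano-3-nitrobenzoic acid (10 mol%), K3PO4, THF, 90 °C; then K2CO3, MeOH, rt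
Reagents that add atoms: none
Why: Iridium-catalysed transfer-hydrogenative carbonyl (α-acyloxy)allylation from the alcohol oxidation level: the transient enal is attacked by the (E)-α-acetoxyallyliridium species through a closed chair transition state, which should give the anti (erythro) C8/C9 relationship with the chiral bisphosphine setting the absolute configuration, and methanolysis then frees the diol.

Step 7
Reactants: 13 (3R,4S,5E)-7-{[tert-butyl(dimethyl)silyl]oxy}-5-methylhepta-1,5-diene-3,4-diol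
Product: 14 tert-butyl({(2E)-3-[(4S,5R)-5-ethenyl-2-(4-methoxyphenyl)-1,3-dioxolan-4-yl]but-2-en-1-yl}oxy)dimethylsilane
Conditions: 4-MeOC6H4CH(OMe)2, PPTS (cat.), CH2Cl2, rt
Reagents that add atoms: 4-methoxybenzaldehyde dimethyl acetal, COc1ccc(C(OC)OC)cc1
Why: Acid-catalysed transacetalization of the 1,2-diol, the new acetal carbon forming as an epimer mixture that is erased in step 8.

Step 8
Reactants: 14 tert-butyl({(2E)-3-[(4S,5R)-5-ethenyl-2-(4-methoxyphenyl)-1,3-dioxolan-4-yl]but-2-en-1-yl}oxy)dimethylsilane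
Product: 15 (3R,4S,5E)-7-{[tert-butyl(dimethyl)silyl]oxy}-4-[(4-methoxybenzyl)oxy]-5-methylhepta-1,5-dien-3-ol
Conditions: DIBAL-H (3 equiv), CH2Cl2, −78 to 0 °C
Reagents that add atoms: none
Why: Regioselective reductive opening of the 4-methoxybenzylidene acetal, in which the aluminium hydride should coordinate the less hindered O8 next to the vinyl group so that the PMB ether remains on O9 next to the methyl-bearing alkene carbon.

Step 9
Reactants: 15 (3R,4S,5E)-7-{[tert-butyl(dimethyl)silyl]oxy}-4-[(4-methoxybenzyl)oxy]-5-methylhepta-1,5-dien-3-ol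
Product: 16 (1R,2R)-1-[(2S,3R)-3-({[tert-butyl(dimethyl)silyl]oxy}methyl)-2-methyloxiran-2-yl]-1-[(4-methoxybenzyl)oxy]but-3-en-2-ol
Conditions: D-fructose-derived Shi ketone (30 mol%), KHSO5 (Oxone), K2CO3, Bu4NHSO4, MeCN/CH2(OMe)2, aq. Na2B4O7 buffer, 0 °C
Reagents that add atoms: potassium peroxymonosulfate, [K+].[O-]S(=O)(=O)OO
Why: Shi asymmetric epoxidation (chiral dioxirane, spiro transition state) should oxidise only the electron-rich trisubstituted (E)-alkene, the catalyst setting C10 as S and C1 as R while the monosubstituted vinyl group is left untouched.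

Step 10
Reactants: 16 (1R,2R)-1-[(2S,3R)-3-({[tert-butyl(dimethyl)silyl]oxy}methyl)-2-methyloxiran-2-yl]-1-[(4-methoxybenzyl)oxy]but-3-en-2-ol; 17 2-(bromomethyl)prop-2-enoic acid
Product: 18 (1R,2R)-1-[(2S,3R)-3-({[tert-butyl(dimethyl)silyl]oxy}methyl)-2-methyloxiran-2-yl]-1-[(4-methoxybenzyl)oxy]but-3-en-2-yl 2-(bromomethyl)prop-2-enoate
Conditions: DIC, DMAP (5 mol%), CH2Cl2, 0 °C
Reagents that add atoms: none
Why: Steglich esterification of the secondary allylic alcohol, run cold with little DMAP so that the allylic bromide is not displaced.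

Step 11
Reactants: 18 (1R,2R)-1-[(2S,3R)-3-({[tert-butyl(dimethyl)silyl]oxy}methyl)-2-methyloxiran-2-yl]-1-[(4-methoxybenzyl)oxy]but-3-en-2-yl 2-(bromomethyl)prop-2-enoate
Product: 19 (5R)-3-(bromomethyl)-5-{(R)-[(2S,3R)-3-({[tert-butyl(dimethyl)silyl]oxy}methyl)-2-methyloxiran-2-yl][(4-methoxybenzyl)oxy]methyl}furan-2(5H)-one
Conditions: second-generation Grubbs catalyst RuCl2(=CHPh)(H2IMes)(PCy3) (10 mol%), toluene, 80 °C
Reagents that add atoms: none
Why: Ring-closing metathesis of the vinyl group with the 1,1-disubstituted acrylate should close the five-membered butenolide with loss of ethene, leaving the C8 stereocenter untouched.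

Step 12
Reactants: 19 (5R)-3-(bromomethyl)-5-{(R)-[(2S,3R)-3-({[tert-butyl(dimethyl)silyl]oxy}methyl)-2-methyloxiran-2-yl][(4-methoxybenzyl)oxy]methyl}furan-2(5H)-one; 7 (2E)-4-{[tert-butyl(diphenyl)silyl]oxy}-3-[(trimethylsilyl)methyl]but-2-enal
Product: 21 (4S,5R)-4-{(1R,2E)-4-{[tert-butyl(diphenyl)silyl]oxy}-1-hydroxy-3-[(trimethylsilyl)methyl]but-2-en-1-yl}-5-{(R)-[(2S,3R)-3-({[tert-butyl(dimethyl)silyl]oxy}methyl)-2-methyloxiran-2-yl][(4-methoxybenzyl)oxy]methyl}-3-methylidenedihydrofuran-2(3H)-one, via allylzinc bromide 20 (not isolated)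
Conditions: Zn dust, THF/sat. aq. NH4Cl, 0 °C to rt
Reagents that add atoms: none
Why: Barbier-type 2-(alkoxycarbonyl)allylation in which the allylzinc should react at its γ-carbon C7 through a closed Zimmerman–Traxler transition state, anti to the C8 substituent (7,8-trans lactone), its ring-locked (E)-geometry giving the anti adduct, which is the C6 epimer required for the invertive esterification of step 13.

Step 13
Reactants: 21 (4S,5R)-4-{(1R,2E)-4-{[tert-butyl(diphenyl)silyl]oxy}-1-hydroxy-3-[(trimethylsilyl)methyl]but-2-en-1-yl}-5-{(R)-[(2S,3R)-3-({[tert-butyl(dimethyl)silyl]oxy}methyl)-2-methyloxiran-2-yl][(4-methoxybenzyl)oxy]methyl}-3-methylidenedihydrofuran-2(3H)-one; 22 (2Z)-2-methylbut-2-enoic acid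
Product: 23 (1S,2E)-4-{[tert-butyl(diphenyl)silyl]oxy}-1-[(2R,3S)-2-{(R)-[(2S,3R)-3-({[tert-butyl(dimethyl)silyl]oxy}methyl)-2-methyloxiran-2-yl][(4-methoxybenzyl)oxy]methyl}-4-methylidene-5-oxooxolan-3-yl]-3-[(trimethylsilyl)methyl]but-2-en-1-yl (2Z)-2-methylbut-2-enoate
Conditions: PPh3, DIAD, toluene, 0 °C to rt
Reagents that add atoms: none
Why: Mitsunobu esterification should install the angelate with SN2 inversion at C6 under neutral conditions that do not isomerise the (Z)-ester, SN2′ attack being disfavoured at the fully substituted C4.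

Step 14
Reactants: 23 (1S,2E)-4-{[tert-butyl(diphenyl)silyl]oxy}-1-[(2R,3S)-2-{(R)-[(2S,3R)-3-({[tert-butyl(dimethyl)silyl]oxy}methyl)-2-methyloxiran-2-yl][(4-methoxybenzyl)oxy]methyl}-4-methylidene-5-oxooxolan-3-yl]-3-[(trimethylsilyl)methyl]but-2-en-1-yl (2Z)-2-methylbut-2-enoate
Product: 24 (3aS,4S,5S,6R,7S,7aR)-5-(3-{[tert-butyl(diphenyl)silyl]oxy}prop-1-en-2-yl)-6-[(1S)-2-{[tert-butyl(dimethyl)silyl]oxy}-1-hydroxyethyl]-7-[(4-methoxybenzyl)oxy]-6-methyl-3-methylidene-2-oxooctahydro-1-benzofuran-4-yl (2Z)-2-methylbut-2-enoate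
Conditions: BF3·OEt2 (2 equiv), CH2Cl2, −78 °C; aq. NaHCO3
Reagents that add atoms: none
Why: BF3 activates the trisubstituted oxirane and the allylsilane attacks its tertiary carbon C10 through its γ-carbon C5 (anti SE2′), the β-silyl cation at C4 collapsing with loss of the silyl group to the exocyclic C4=C3 methylene; the closest known reaction type is the Lewis-acid-mediated intramolecular epoxide–allylsilane (Hosomi–Sakurai-type) cyclization. The cyclohexane closes in the 6-exo-tet mode, the epoxide oxygen ending outside the ring on C1. C10 is set by stereospecific backside attack on the epoxide carbon fixed in step 9, C1 is carried over unchanged, and C5 is set by a chair transition state anchored by the trans-fused lactone (C7 and C8 equatorial) in which the propenyl unit on C5 is equatorial. The step needs attack at C10 and not at C1, which the six- against seven-membered ring size and the tertiary against secondary carbon should secure. It also needs ring closure to be faster than a 1,2-shift from C9, which the high nucleophilicity of the 2-substituted allylsilane and the lack of an antiperiplanar migrating group in the reactive conformer should secure. The lactone methylene and the angelate are too electron-poor to intervene at −78 °C.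

Step 15
Reactants: 24 (3aS,4S,5S,6R,7S,7aR)-5-(3-{[tert-butyl(diphenyl)silyl]oxy}prop-1-en-2-yl)-6-[(1S)-2-{[tert-butyl(dimethyl)silyl]oxy}-1-hydroxyethyl]-7-[(4-methoxybenzyl)oxy]-6-methyl-3-methylidene-2-oxooctahydro-1-benzofuran-4-yl (2Z)-2-methylbut-2-enoate
Product: 25 the C1 methanesulfonate of 24
Conditions: MsCl, Et3N, CH2Cl2, −20 °C
Reagents that add atoms: methanesulfonyl chloride, CS(=O)(=O)Cl
Why: Sulfonylation (via sulfene) of the only free hydroxyl turns the C1 oxygen into a leaving group without touching the stereocenter.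

Step 16
Reactants: 25 the C1 methanesulfonate of 24
Product: 28 (3aS,4S,5S,6R,7S,7aR)-5-(3-hydroxyprop-1-en-2-yl)-7-[(4-methoxybenzyl)oxy]-6-methyl-3-methylidene-6-[(2R)-oxiran-2-yl]-2-oxooctahydro-1-benzofuran-4-yl (2Z)-2-methylbut-2-enoate, via hydroxy mesylate 26 (not isolated), via silyl ether epoxide 27 (not isolated)
Conditions: TBAF (4 equiv), THF, 0 °C to rt
Reagents that add atoms: none
Why: Fluoride cleaves the primary TBS ether, the C2 alkoxide displaces the neighbouring mesylate in a 3-exo-tet Williamson closure with inversion at C1 to give the (R)-oxirane, and the TBDPS ether is then cleaved as well.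

Step 17
Reactants: 28 (3aS,4S,5S,6R,7S,7aR)-5-(3-hydroxyprop-1-en-2-yl)-7-[(4-methoxybenzyl)oxy]-6-methyl-3-methylidene-6-[(2R)-oxiran-2-yl]-2-oxooctahydro-1-benzofuran-4-yl (2Z)-2-methylbut-2-enoate
Product: 29 (3aS,4S,5S,6S,7S,7aR)-7-hydroxy-5-(3-hydroxyprop-1-en-2-yl)-6-methyl-3-methylidene-6-[(2R)-oxiran-2-yl]-2-oxooctahydro-1-benzofuran-4-yl (2Z)-2-methylbut-2-enoate
Conditions: DDQ, CH2Cl2/pH 7 buffer, 0 °C
Reagents that add atoms: none
Why: Oxidative cleavage of the PMB ether (hydride abstraction to the oxocarbenium ion, then hydrolysis) should leave the ester, the oxirane and the electron-poor alkenes untouched.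

Step 18
Reactants: 29 (3aS,4S,5S,6S,7S,7aR)-7-hydroxy-5-(3-hydroxyprop-1-en-2-yl)-6-methyl-3-methylidene-6-[(2R)-oxiran-2-yl]-2-oxooctahydro-1-benzofuran-4-yl (2Z)-2-methylbut-2-enoate
Product: 30 (3aS,4S,5R,6S,7S,7aR)-7-hydroxy-6-methyl-3-methylidene-6-[(2R)-oxiran-2-yl]-2-oxo-5-(3-oxoprop-1-en-2-yl)octahydro-1-benzofuran-4-yl (2Z)-2-methylbut-2-enoate (CNP0113462.3)
Conditions: MnO2 (activated, excess), CH2Cl2, rt
Reagents that add atoms: none
Why: Manganese dioxide oxidation is selective for the allylic primary alcohol, which gives the 2-substituted acrolein while the non-allylic C9 hydroxyl stays.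

Compound list

1 | prop-2-yn-1-ol | C#CCO | starting material
2 | (trimethylsilyl)methylmagnesium chloride | C[Si](C)(C)C[Mg]Cl | starting material
3 | chloromagnesium (2E)-3-(chloromagnesio)-2-[(trimethylsilyl)methyl]prop-2-en-1-olate | Cl[Mg]OC/C(=C\[Mg]Cl)C[Si](C)(C)C | intermediate (not isolated)
4 | (2E)-3-iodo-2-[(trimethylsilyl)methyl]prop-2-en-1-ol | OC/C(=C\I)C[Si](C)(C)C | intermediate
5 | tert-butyl({(2E)-3-iodo-2-[(trimethylsilyl)methyl]prop-2-en-1-yl}oxy)diphenylsilane | CC(C)(C)[Si](OC/C(=C\I)C[Si](C)(C)C)(c1ccccc1)c1ccccc1 | intermediate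
6 | {(1E)-3-{[tert-butyl(diphenyl)silyl]oxy}-2-[(trimethylsilyl)methyl]prop-1-en-1-yl}lithium | CC(C)(C)[Si](OC/C(=C\[Li])C[Si](C)(C)C)(c1ccccc1)c1ccccc1 | intermediate (not isolated)
7 | (2E)-4-{[tert-butyl(diphenyl)silyl]oxy}-3-[(trimethylsilyl)methyl]but-2-enal | O=C/C=C(\CO[Si](c1ccccc1)(c1ccccc1)C(C)(C)C)C[Si](C)(C)C | intermediate
8 | 3-methylbut-2-en-1-ol | CC(C)=CCO | starting material
9 | tert-butyldimethyl[(3-methylbut-2-en-1-yl)oxy]silane | CC(C)=CCO[Si](C)(C)C(C)(C)C | intermediate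
10 | (2E)-4-{[tert-butyl(dimethyl)silyl]oxy}-2-methylbut-2-en-1-ol | OC/C(C)=C/CO[Si](C)(C)C(C)(C)C | intermediate
11 | prop-2-ene-1,1-diyl diacetate | C=CC(OC(C)=O)OC(C)=O | starting material
12 | (3R,4S,5E)-7-{[tert-butyl(dimethyl)silyl]oxy}-4-hydroxy-5-methylhepta-1,5-dien-3-yl acetate | C=C[C@@H](OC(C)=O)[C@@H](O)/C(C)=C/CO[Si](C)(C)C(C)(C)C | intermediate (not isolated)
13 | (3R,4S,5E)-7-{[tert-butyl(dimethyl)silyl]oxy}-5-methylhepta-1,5-diene-3,4-diol | C=C[C@@H](O)[C@@H](O)/C(C)=C/CO[Si](C)(C)C(C)(C)C | intermediate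
14 | tert-butyl({(2E)-3-[(4S,5R)-5-ethenyl-2-(4-methoxyphenyl)-1,3-dioxolan-4-yl]but-2-en-1-yl}oxy)dimethylsilane, both epimers at the acetal carbon | C=C[C@H]1OC(c2ccc(OC)cc2)O[C@H]1/C(C)=C/CO[Si](C)(C)C(C)(C)C | intermediate
15 | (3R,4S,5E)-7-{[tert-butyl(dimethyl)silyl]oxy}-4-[(4-methoxybenzyl)oxy]-5-methylhepta-1,5-dien-3-ol | O[C@@H]([C@@H](OCc1ccc(OC)cc1)/C(C)=C/CO[Si](C)(C)C(C)(C)C)C=C | intermediate
16 | (1R,2R)-1-[(2S,3R)-3-({[tert-butyl(dimethyl)silyl]oxy}methyl)-2-methyloxiran-2-yl]-1-[(4-methoxybenzyl)oxy]but-3-en-2-ol | O[C@@H]([C@@H](OCc1ccc(OC)cc1)[C@@]1(C)O[C@@H]1CO[Si](C)(C)C(C)(C)C)C=C | intermediate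
17 | 2-(bromomethyl)prop-2-enoic acid | OC(=O)C(=C)CBr | starting material
18 | (1R,2R)-1-[(2S,3R)-3-({[tert-butyl(dimethyl)silyl]oxy}methyl)-2-methyloxiran-2-yl]-1-[(4-methoxybenzyl)oxy]but-3-en-2-yl 2-(bromomethyl)prop-2-enoate | C=C(CBr)C(=O)O[C@@H]([C@@H](OCc1ccc(OC)cc1)[C@@]1(C)O[C@@H]1CO[Si](C)(C)C(C)(C)C)C=C | intermediate
19 | (5R)-3-(bromomethyl)-5-{(R)-[(2S,3R)-3-({[tert-butyl(dimethyl)silyl]oxy}methyl)-2-methyloxiran-2-yl][(4-methoxybenzyl)oxy]methyl}furan-2(5H)-one | O=C1O[C@@H]([C@@H](OCc2ccc(OC)cc2)[C@@]2(C)O[C@@H]2CO[Si](C)(C)C(C)(C)C)C=C1CBr | intermediate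
20 | allylzinc bromide formed from 19 (zinc in place of bromine on C13) | O=C1O[C@@H]([C@@H](OCc2ccc(OC)cc2)[C@@]2(C)O[C@@H]2CO[Si](C)(C)C(C)(C)C)C=C1C[Zn]Br | intermediate (not isolated)
21 | (4S,5R)-4-{(1R,2E)-4-{[tert-butyl(diphenyl)silyl]oxy}-1-hydroxy-3-[(trimethylsilyl)methyl]but-2-en-1-yl}-5-{(R)-[(2S,3R)-3-({[tert-butyl(dimethyl)silyl]oxy}methyl)-2-methyloxiran-2-yl][(4-methoxybenzyl)oxy]methyl}-3-methylidenedihydrofuran-2(3H)-one | C=C1C(=O)O[C@@H]([C@@H](OCc2ccc(OC)cc2)[C@@]2(C)O[C@@H]2CO[Si](C)(C)C(C)(C)C)[C@@H]1[C@H](O)/C=C(\CO[Si](c1ccccc1)(c1ccccc1)C(C)(C)C)C[Si](C)(C)C | intermediate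
22 | (2Z)-2-methylbut-2-enoic acid (angelic acid) | C/C=C(/C)C(=O)O | starting material
23 | (1S,2E)-4-{[tert-butyl(diphenyl)silyl]oxy}-1-[(2R,3S)-2-{(R)-[(2S,3R)-3-({[tert-butyl(dimethyl)silyl]oxy}methyl)-2-methyloxiran-2-yl][(4-methoxybenzyl)oxy]methyl}-4-methylidene-5-oxooxolan-3-yl]-3-[(trimethylsilyl)methyl]but-2-en-1-yl (2Z)-2-methylbut-2-enoate | C=C1C(=O)O[C@@H]([C@@H](OCc2ccc(OC)cc2)[C@@]2(C)O[C@@H]2CO[Si](C)(C)C(C)(C)C)[C@@H]1[C@@H](OC(=O)/C(C)=C\C)/C=C(\CO[Si](c1ccccc1)(c1ccccc1)C(C)(C)C)C[Si](C)(C)C | intermediate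
24 | (3aS,4S,5S,6R,7S,7aR)-5-(3-{[tert-butyl(diphenyl)silyl]oxy}prop-1-en-2-yl)-6-[(1S)-2-{[tert-butyl(dimethyl)silyl]oxy}-1-hydroxyethyl]-7-[(4-methoxybenzyl)oxy]-6-methyl-3-methylidene-2-oxooctahydro-1-benzofuran-4-yl (2Z)-2-methylbut-2-enoate | C=C1C(=O)O[C@@H]2[C@@H]1[C@@H](OC(=O)/C(C)=C\C)[C@@H](C(=C)CO[Si](c1ccccc1)(c1ccccc1)C(C)(C)C)[C@](C)([C@H](O)CO[Si](C)(C)C(C)(C)C)[C@@H]2OCc1ccc(OC)cc1 | intermediate
25 | (3aS,4S,5S,6S,7S,7aR)-5-(3-{[tert-butyl(diphenyl)silyl]oxy}prop-1-en-2-yl)-6-[(1S)-2-{[tert-butyl(dimethyl)silyl]oxy}-1-[(methylsulfonyl)oxy]ethyl]-7-[(4-methoxybenzyl)oxy]-6-methyl-3-methylidene-2-oxooctahydro-1-benzofuran-4-yl (2Z)-2-methylbut-2-enoate | C=C1C(=O)O[C@@H]2[C@@H]1[C@@H](OC(=O)/C(C)=C\C)[C@@H](C(=C)CO[Si](c1ccccc1)(c1ccccc1)C(C)(C)C)[C@](C)([C@H](OS(C)(=O)=O)CO[Si](C)(C)C(C)(C)C)[C@@H]2OCc1ccc(OC)cc1 | intermediate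
26 | (3aS,4S,5S,6S,7S,7aR)-5-(3-{[tert-butyl(diphenyl)silyl]oxy}prop-1-en-2-yl)-6-[(1S)-2-hydroxy-1-[(methylsulfonyl)oxy]ethyl]-7-[(4-methoxybenzyl)oxy]-6-methyl-3-methylidene-2-oxooctahydro-1-benzofuran-4-yl (2Z)-2-methylbut-2-enoate | C=C1C(=O)O[C@@H]2[C@@H]1[C@@H](OC(=O)/C(C)=C\C)[C@@H](C(=C)CO[Si](c1ccccc1)(c1ccccc1)C(C)(C)C)[C@](C)([C@H](OS(C)(=O)=O)CO)[C@@H]2OCc1ccc(OC)cc1 | intermediate (not isolated)
27 | (3aS,4S,5S,6R,7S,7aR)-5-(3-{[tert-butyl(diphenyl)silyl]oxy}prop-1-en-2-yl)-7-[(4-methoxybenzyl)oxy]-6-methyl-3-methylidene-6-[(2R)-oxiran-2-yl]-2-oxooctahydro-1-benzofuran-4-yl (2Z)-2-methylbut-2-enoate | C=C1C(=O)O[C@@H]2[C@@H]1[C@@H](OC(=O)/C(C)=C\C)[C@@H](C(=C)CO[Si](c1ccccc1)(c1ccccc1)C(C)(C)C)[C@](C)([C@@H]1CO1)[C@@H]2OCc1ccc(OC)cc1 | intermediate (not isolated)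
28 | (3aS,4S,5S,6R,7S,7aR)-5-(3-hydroxyprop-1-en-2-yl)-7-[(4-methoxybenzyl)oxy]-6-methyl-3-methylidene-6-[(2R)-oxiran-2-yl]-2-oxooctahydro-1-benzofuran-4-yl (2Z)-2-methylbut-2-enoate | C=C1C(=O)O[C@@H]2[C@@H]1[C@@H](OC(=O)/C(C)=C\C)[C@@H](C(=C)CO)[C@](C)([C@@H]1CO1)[C@@H]2OCc1ccc(OC)cc1 | intermediate
29 | (3aS,4S,5S,6S,7S,7aR)-7-hydroxy-5-(3-hydroxyprop-1-en-2-yl)-6-methyl-3-methylidene-6-[(2R)-oxiran-2-yl]-2-oxooctahydro-1-benzofuran-4-yl (2Z)-2-methylbut-2-enoate | C=C1C(=O)O[C@@H]2[C@@H]1[C@@H](OC(=O)/C(C)=C\C)[C@@H](C(=C)CO)[C@](C)([C@@H]1CO1)[C@@H]2O | intermediate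
30 | (3aS,4S,5R,6S,7S,7aR)-7-hydroxy-6-methyl-3-methylidene-6-[(2R)-oxiran-2-yl]-2-oxo-5-(3-oxoprop-1-en-2-yl)octahydro-1-benzofuran-4-yl (2Z)-2-methylbut-2-enoate (CNP0113462.3) | C=C1C(=O)O[C@@H]2[C@@H]1[C@@H](OC(=O)/C(C)=C\C)[C@@H](C(=C)C=O)[C@](C)([C@@H]1CO1)[C@@H]2O | target

Total step count: 18. Longest linear sequence: 15 steps (steps 4 to 18, from 8).

Steps most likely to fail

Step 14. A 1,2-shift from C9 onto the developing C10 cation (semipinacol-type rearrangement) or protodesilylation may outrun ring closure, and closure through a non-chair transition state would erode the C5 configuration. The fallback sets out from 23 and returns at 29; it replaces the epoxide electrophile by a π-allylpalladium electrophile and introduces the oxirane afterwards.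
- The oxirane of 23 would be deoxygenated with retention of alkene geometry (CH3ReO3 cat., PPh3, benzene, rt) to the deoxygenated (E)-alkene F1.
- The primary TBS ether would be removed selectively (PPTS, MeOH) to give allylic alcohol F2, which methyl chloroformate and pyridine convert into allylic carbonate F3.
- Zerovalent palladium (Pd(PPh3)4, THF, 60 °C) ionises the carbonate, and the allylsilane should attack the π-allyl complex at its more substituted terminus C10 in the six-membered mode to give vinylcyclohexane F4. This is an intramolecular Tsuji–Trost allylation through a chair transition state with both alkenyl groups equatorial.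
- DDQ frees the C9 hydroxyl to give alcohol F5, which directs vanadium-catalysed epoxidation (VO(acac)2, t-BuOOH) of the homoallylic vinyl group to oxirane F6.
- TBAF buffered with acetic acid removes the silyl ether to reach 29.

Step 13. SN2 displacement at the hindered allylic C6 oxyphosphonium ion may be too slow, so that elimination or partial retention competes. The fallback sets out from 21 and returns at 23; it sets C6 by oxidation and reagent-controlled reduction instead of by substitution.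
- Dess–Martin periodinane (NaHCO3, CH2Cl2, 0 °C) would give enone F7, used at once because its exocyclic alkene can migrate into conjugation.
- Corey–Bakshi–Shibata reduction (2-methyl-CBS-oxazaborolidine antipode chosen for the 6S carbinol, catecholborane, −78 °C) should give the C6-epimeric alcohol F8.
- Yamaguchi esterification with 22 (2,4,6-trichlorobenzoyl chloride, Et3N, then DMAP, toluene) proceeds with retention and gives 23.

Step 8. Hydride delivery may not discriminate between the two acetal oxygens, leaving the PMB ether partly on O8. The fallback sets out from 12 and returns at 15; it uses the differentiation already present in the allylation product.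
- 12 would be isolated after the iridium-catalysed coupling without methanolysis.
- Its free C9 hydroxyl would be etherified (4-methoxybenzyl trichloroacetimidate, La(OTf)3 cat., toluene) to give PMB ether acetate F9.
- Methanolysis of the acetate (K2CO3, MeOH) gives 15.

Further compounds

F1 | step 14 | deoxygenated (E)-alkene analogue of 23 (C10=C1 alkene in place of the oxirane) | C=C1C(=O)O[C@@H]([C@@H](OCc2ccc(OC)cc2)/C(C)=C/CO[Si](C)(C)C(C)(C)C)[C@@H]1[C@@H](OC(=O)/C(C)=C\C)/C=C(\CO[Si](c1ccccc1)(c1ccccc1)C(C)(C)C)C[Si](C)(C)C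
F2 | step 14 | allylic alcohol (free C2 hydroxyl) derived from F1 | C=C1C(=O)O[C@@H]([C@@H](OCc2ccc(OC)cc2)/C(C)=C/CO)[C@@H]1[C@@H](OC(=O)/C(C)=C\C)/C=C(\CO[Si](c1ccccc1)(c1ccccc1)C(C)(C)C)C[Si](C)(C)C
F3 | step 14 | allylic methyl carbonate of F2 | C=C1C(=O)O[C@@H]([C@@H](OCc2ccc(OC)cc2)/C(C)=C/COC(=O)OC)[C@@H]1[C@@H](OC(=O)/C(C)=C\C)/C=C(\CO[Si](c1ccccc1)(c1ccccc1)C(C)(C)C)C[Si](C)(C)C
F4 | step 14 | vinylcyclohexane (10-vinyl, 9-O-PMB, 15-O-TBDPS analogue of 28) | C=C1C(=O)O[C@@H]2[C@@H]1[C@@H](OC(=O)/C(C)=C\C)[C@@H](C(=C)CO[Si](c1ccccc1)(c1ccccc1)C(C)(C)C)[C@](C)(C=C)[C@@H]2OCc1ccc(OC)cc1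
F5 | step 14 | 9-hydroxy vinylcyclohexane obtained from F4 | C=C1C(=O)O[C@@H]2[C@@H]1[C@@H](OC(=O)/C(C)=C\C)[C@@H](C(=C)CO[Si](c1ccccc1)(c1ccccc1)C(C)(C)C)[C@](C)(C=C)[C@@H]2O
F6 | step 14 | 15-O-TBDPS ether of 29 | C=C1C(=O)O[C@@H]2[C@@H]1[C@@H](OC(=O)/C(C)=C\C)[C@@H](C(=C)CO[Si](c1ccccc1)(c1ccccc1)C(C)(C)C)[C@](C)([C@@H]1CO1)[C@@H]2O
F7 | step 13 | C6 enone obtained from 21 | C=C1C(=O)O[C@@H]([C@@H](OCc2ccc(OC)cc2)[C@@]2(C)O[C@@H]2CO[Si](C)(C)C(C)(C)C)[C@@H]1C(=O)/C=C(\CO[Si](c1ccccc1)(c1ccccc1)C(C)(C)C)C[Si](C)(C)C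
F8 | step 13 | (6S)-alcohol, the C6 epimer of 21 | C=C1C(=O)O[C@@H]([C@@H](OCc2ccc(OC)cc2)[C@@]2(C)O[C@@H]2CO[Si](C)(C)C(C)(C)C)[C@@H]1[C@@H](O)/C=C(\CO[Si](c1ccccc1)(c1ccccc1)C(C)(C)C)C[Si](C)(C)C
F9 | step 8 | (3R,4S,5E)-7-{[tert-butyl(dimethyl)silyl]oxy}-4-[(4-methoxybenzyl)oxy]-5-methylhepta-1,5-dien-3-yl acetate | C=C[C@@H](OC(C)=O)[C@@H](OCc1ccc(OC)cc1)/C(C)=C/CO[Si](C)(C)C(C)(C)C
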